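C-numbers are briarellin numbering (C16 = OCH2, C18 = Me on C3, C19 = CH2 on C7, C20 = Me on C11); β = face of the cyclohexane carrying C2 and C9, α = the other face.
23 ⇐ cis-diol 22 ⇐ cyclic carbonate 21 ⇐ 11α,12α-epoxide 20 (CO2 insertion with double inversion at C12 gives the cis-diol).
20 ⇐ 6/10 carbocycle 17: double epoxidation, transannular C9–O→C2 epoxide opening (2,9-ether bridge), then C3–O→C16 closure (oxepane); both ethers are made last, on the finished carbocycle.
17 ⇐ aldehyde 16 by a Type II carbonyl-ene closure of the ten-membered ring (C8–C9) ⇐ ester 10 (hydroboration sets C15; ketone → 2-methylallyl terminus).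
10 ⇐ (R)-carvone-derived dienoate 4 + Z-alkenylcopper 8 (from chloro ketal 5 and propyne 6). Ring order: cyclohexane (chiral pool) → cyclodecane → tetrahydrofuran/oxonane → oxepane.

Assumption: operations telescoped in one flask count as one step; DMDO and the Lombardo reagent are used as pre-made stock reagents.

Step 1
Reactants: 1 (R)-(−)-carvone
Product: 3 (3R)-6-methyl-3-(prop-1-en-2-yl)cyclohexa-1,5-dien-1-yl trifluoromethanesulfonate, via lithium dienolate 2 (not isolated)
Conditions: LDA, THF, −78 °C; PhNTf2, −78 → 0 °C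
Reagents that add atoms: N-phenyl-bis(trifluoromethanesulfonimide), FC(F)(F)S(=O)(=O)N(c1ccccc1)S(=O)(=O)C(F)(F)F
Why: Kinetic α′-deprotonation gives the cross-conjugated dienolate, which is O-sulfonylated (enol triflate formation); the C14 stereocentre is not touched.

Step 2
Reactants: 3 dienyl triflate
Product: 4 methyl (3R)-6-methyl-3-(prop-1-en-2-yl)cyclohexa-1,5-diene-1-carboxylate
Conditions: Pd(OAc)2 (5 mol %), dppf, CO (1 atm), MeOH, Et3N, DMF, 60 °C
Reagents that add atoms: carbon monoxide, [C-]#[O+]; methanol, CO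
Why: Pd-catalysed methoxycarbonylation of the enol triflate (oxidative addition, CO insertion, methanolysis) installs C9 as the ester of a cross-conjugated dienoate.

Step 3
Reactants: 4 methyl dienoate; 5 2-(3-chloropropyl)-2-methyl-1,3-dioxolane; 6 propyne
Product: 10 methyl (1S,5R,6S)-2-methyl-6-[(1Z)-2-methyl-5-(2-methyl-1,3-dioxolan-2-yl)pent-1-en-1-yl]-5-(prop-1-en-2-yl)cyclohex-2-ene-1-carboxylate, via Grignard reagent 7 (not isolated), via Z-alkenylcopper 8 (not isolated), via silyl ketene acetal 9 (not isolated)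
Conditions: 5, Mg, THF; CuBr·SMe2, Et2O/Me2S, −45 °C; 6, −25 °C; 4, TMSCl, THF, −78 → −30 °C; AcOH, −78 °C
Reagents that add atoms: none
Why: Normant syn-carbocupration of propyne fixes the Z-trisubstituted C2=C3 bond, the TMSCl-accelerated 1,4-addition occurs anti to the C14 isopropenyl group (sets C1), and kinetic α-protonation of the dienyl ketene acetal from the face opposite the new C1 substituent places CO2Me cis to it (sets C10, leaves C11=C12 deconjugated).

Step 4
Reactants: 10 ester ketal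
Product: 13 methyl (1S,5R,6R)-5-[(2R)-1-hydroxypropan-2-yl]-2-methyl-6-[(1Z)-2-methyl-6-oxohept-1-en-1-yl]cyclohex-2-ene-1-carboxylate, via B-alkyl-9-BBN adduct 11 (not isolated), via hydroxy ketal 12 (not isolated)
Conditions: 9-BBN, THF, 0 °C → rt; NaOAc, 30% H2O2; then 1 M HCl, THF, rt
Reagents that add atoms: hydrogen peroxide, OO; water, O
Why: Hydroboration–oxidation with 9-BBN touches only the 1,1-disubstituted alkene; with C14–H eclipsing that alkene (A1,3 model) boron adds from the face away from the C1 branch, which sets C15, and acid hydrolysis of the dioxolane then frees the methyl ketone.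

Step 5
Reactants: 13 keto alcohol
Product: 14 methyl (1S,5R,6R)-2-methyl-6-[(1Z)-2-methyl-6-oxohept-1-en-1-yl]-5-[(2R)-1-(tosyloxy)propan-2-yl]cyclohex-2-ene-1-carboxylate
Conditions: TsCl, pyridine, DMAP (cat.), CH2Cl2, 0 °C
Reagents that add atoms: p-toluenesulfonyl chloride, Cc1ccc(cc1)S(Cl)(=O)=O
Why: Tosylation of the only hydroxyl makes C16 the electrophile for the later oxepane closure; no stereocentre is involved.

Step 6
Reactants: 14 keto tosylate
Product: 15 methyl (1S,5R,6R)-6-[(1Z)-2,6-dimethylhepta-1,6-dien-1-yl]-2-methyl-5-[(2R)-1-(tosyloxy)propan-2-yl]cyclohex-2-ene-1-carboxylate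
Conditions: Lombardo reagent (Zn, CH2Br2, TiCl4), THF/CH2Cl2, 0 °C → rt
Reagents that add atoms: dibromomethane (CH2 source of the Lombardo reagent), BrCBr
Why: Takai–Lombardo methylenation is non-basic and ketone-selective, so the ester, the epimerisable C10–H and the tosylate survive while the 2-methylallyl ene donor is formed.

Step 7
Reactants: 15 ester
Product: 16 (1S,5R,6R)-6-[(1Z)-2,6-dimethylhepta-1,6-dien-1-yl]-2-methyl-5-[(2R)-1-(tosyloxy)propan-2-yl]cyclohex-2-ene-1-carbaldehyde
Conditions: DIBAL-H (1.05 equiv), CH2Cl2, −78 °C; Rochelle salt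
Reagents that add atoms: none
Why: Partial ester reduction with DIBAL-H (tetrahedral aluminate stable at −78 °C) gives the aldehyde without base, so C10 stays cis to C1.

Step 8
Reactants: 16 aldehyde
Product: 17 (2Z)-eunicella-2,7(19),11-trien-9-ol 16-tosylate (cis-fused 6/10 carbocycle; H-1 and H-10 α; 9-OH and C15 as in 23)
Conditions: Me2AlCl (1.5 equiv), CH2Cl2 (2 mM, slow addition), −78 → −20 °C
Reagents that add atoms: none
Why: Proposed new method: a Type II carbonyl-ene reaction is used to close a ten-membered carbocycle, the Me2AlCl-bound aldehyde being attacked by the terminal CH2 of the 2-methylallyl unit with transfer of a methyl hydrogen through the usual six-centre transition state (forms C8–C9 and the C7=C19 methylene; Me2AlCl also scavenges protons), with Felkin–Anh approach anti to the C10–C11 vinyl bond expected to give the 9-OH epimer needed; the closest known chemistry is the Me2AlCl-mediated Type II ene cyclisation to 6–8-membered 3-methylenecycloalkanols.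

Step 9
Reactants: 17 bicyclic alcohol
Product: 20 11α,12α-epoxide of the briarellin tetracycle (2,9- and 3,16-ether bridges closed), via bis-epoxide 18 (not isolated), via tetrahydrofuran alcohol 19 (not isolated)
Conditions: DMDO (2.1 equiv), acetone/CH2Cl2, −40 → 0 °C; evaporate; NaH, THF/DMF, 0 → 45 °C
Reagents that add atoms: dimethyldioxirane (DMDO), CC1(C)OO1
Why: Proposed new method: an untested transannular cascade built from known steps, in which DMDO epoxidises the two trisubstituted alkenes (C2=C3 on its exterior face, C11=C12 anti to the axial C10–C9 bond, the 1,1-disubstituted C7=C19 reacting more slowly), the C9 alkoxide opens the 2,3-epoxide at C2 (5-exo, inversion, so the Z-alkene sets C2 and C3) and the released C3 alkoxide displaces the C16 tosylate (7-exo Williamson etherification); the closest known chemistry is the hydroxy-epoxide cyclisation to 2-(1-hydroxyalkyl)tetrahydrofurans and sulfonate-displacement closure of oxepanes by tertiary alcohols.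

Step 10
Reactants: 20 tetracyclic epoxide
Product: 21 11α,12α-cyclic carbonate of the tetracycle
Conditions: CO2 (10 bar), Al(III) amino-tris(phenolate) (5 mol %), PPNCl (10 mol %), 2-butanone, 85 °C
Reagents that add atoms: carbon dioxide, O=C=O
Why: Halide-cocatalysed CO2/epoxide coupling: chloride opens the epoxide at secondary C12 (trans-diaxial), the C11 alkoxide is carboxylated and the carbonate displaces chloride, so double inversion at C12 gives the cis carbonate, as known for limonene oxide.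

Step 11
Reactants: 21 cyclic carbonate
Product: 22 11α,12α-diol (deoctanoyl target)
Conditions: LiOH, THF/H2O, 40 °C
Reagents that add atoms: none
Why: Saponification of the cyclic carbonate (acyl–oxygen cleavage) releases the cis-diol with both C–O bonds untouched.

Step 12
Reactants: 22 diol
Product: 23 target CNP0286133.1 (12-octanoate)
Conditions: octanoyl chloride, pyridine, DMAP (cat.), CH2Cl2, 0 °C
Reagents that add atoms: octanoyl chloride, CCCCCCCC(Cl)=O
Why: DMAP-catalysed acylation of the equatorial secondary C12–OH; the tertiary C11–OH is too hindered to react.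

Compound list
1 | (R)-(−)-carvone, (5R)-2-methyl-5-(prop-1-en-2-yl)cyclohex-2-en-1-one | CC(=C)[C@@H]1CC=C(C)C(=O)C1 | starting material
2 | lithium (3R)-6-methyl-3-(prop-1-en-2-yl)cyclohexa-1,5-dien-1-olate | CC(=C)[C@@H]1CC=C(C)C(O[Li])=C1 | intermediate
3 | (3R)-6-methyl-3-(prop-1-en-2-yl)cyclohexa-1,5-dien-1-yl trifluoromethanesulfonate | CC(=C)[C@@H]1CC=C(C)C(OS(=O)(=O)C(F)(F)F)=C1 | intermediate
4 | methyl (3R)-6-methyl-3-(prop-1-en-2-yl)cyclohexa-1,5-diene-1-carboxylate | CC(=C)[C@@H]1CC=C(C)C(C(=O)OC)=C1 | intermediate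
5 | 2-(3-chloropropyl)-2-methyl-1,3-dioxolane | ClCCCC1(C)OCCO1 | starting material
6 | propyne | CC#C | starting material
7 | [3-(2-methyl-1,3-dioxolan-2-yl)propyl]magnesium chloride | Cl[Mg]CCCC1(C)OCCO1 | intermediate
8 | (1Z)-2-methyl-5-(2-methyl-1,3-dioxolan-2-yl)pent-1-en-1-ylcopper (MgBrCl complex) | [Cu]/C=C(/C)CCCC1(C)OCCO1 | intermediate
9 | methyl trimethylsilyl ketene acetal of 10 (C9=C10 enol ether; C1 and C14 as in 10) | CC(=C)[C@@H]1CC=C(C)C(=C(OC)O[Si](C)(C)C)[C@H]1/C=C(/C)CCCC2(C)OCCO2 | intermediate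
10 | methyl (1S,5R,6S)-2-methyl-6-[(1Z)-2-methyl-5-(2-methyl-1,3-dioxolan-2-yl)pent-1-en-1-yl]-5-(prop-1-en-2-yl)cyclohex-2-ene-1-carboxylate (ester cis to the alkenyl group, alkenyl trans to isopropenyl) | CC(=C)[C@@H]1CC=C(C)[C@@H](C(=O)OC)[C@H]1/C=C(/C)CCCC2(C)OCCO2 | intermediate
11 | B-alkyl-9-BBN adduct of 10 (boron on C16, C15 as in 13) | B1(C[C@H](C)[C@@H]3CC=C(C)[C@@H](C(=O)OC)[C@H]3/C=C(/C)CCCC4(C)OCCO4)C2CCCC1CCC2 | intermediate
12 | methyl (1S,5R,6R)-5-[(2R)-1-hydroxypropan-2-yl]-2-methyl-6-[(1Z)-2-methyl-5-(2-methyl-1,3-dioxolan-2-yl)pent-1-en-1-yl]cyclohex-2-ene-1-carboxylate | OC[C@H](C)[C@@H]1CC=C(C)[C@@H](C(=O)OC)[C@H]1/C=C(/C)CCCC2(C)OCCO2 | intermediate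
13 | methyl (1S,5R,6R)-5-[(2R)-1-hydroxypropan-2-yl]-2-methyl-6-[(1Z)-2-methyl-6-oxohept-1-en-1-yl]cyclohex-2-ene-1-carboxylate | OC[C@H](C)[C@@H]1CC=C(C)[C@@H](C(=O)OC)[C@H]1/C=C(/C)CCCC(C)=O | intermediate
14 | methyl (1S,5R,6R)-2-methyl-6-[(1Z)-2-methyl-6-oxohept-1-en-1-yl]-5-[(2R)-1-(tosyloxy)propan-2-yl]cyclohex-2-ene-1-carboxylate | Cc1ccc(cc1)S(=O)(=O)OC[C@H](C)[C@@H]2CC=C(C)[C@@H](C(=O)OC)[C@H]2/C=C(/C)CCCC(C)=O | intermediate
15 | methyl (1S,5R,6R)-6-[(1Z)-2,6-dimethylhepta-1,6-dien-1-yl]-2-methyl-5-[(2R)-1-(tosyloxy)propan-2-yl]cyclohex-2-ene-1-carboxylate | Cc1ccc(cc1)S(=O)(=O)OC[C@H](C)[C@@H]2CC=C(C)[C@@H](C(=O)OC)[C@H]2/C=C(/C)CCCC(C)=C | intermediate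
16 | (1S,5R,6R)-6-[(1Z)-2,6-dimethylhepta-1,6-dien-1-yl]-2-methyl-5-[(2R)-1-(tosyloxy)propan-2-yl]cyclohex-2-ene-1-carbaldehyde | Cc1ccc(cc1)S(=O)(=O)OC[C@H](C)[C@@H]2CC=C(C)[C@@H](C=O)[C@H]2/C=C(/C)CCCC(C)=C | intermediate
17 | (2Z)-eunicella-2,7(19),11-trien-9-ol 16-tosylate: cis-fused cyclohexene/cyclodecadiene, H-1 and H-10 α, C14 side chain α, 9-OH and C15 as in 23 | C=C1CCC/C(C)=C\[C@H]2[C@H]([C@@H](C)COS(=O)(=O)c3ccc(C)cc3)CC=C(C)[C@H]2[C@@H](O)C1 | intermediate
18 | 2,3:11,12-bis-epoxide of 17 (2,3-epoxide on the exterior face, 11α,12α-epoxide) | C=C1CCC[C@]3(C)O[C@@H]3[C@H]2[C@H]([C@@H](C)COS(=O)(=O)c5ccc(C)cc5)C[C@@H]4O[C@]4(C)[C@H]2[C@@H](O)C1 | intermediate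
19 | 2,9-ether-bridged tertiary alcohol: 11α,12α-epoxy-3-hydroxy-2,9-epoxyeunicell-7(19)-en-16-yl tosylate (C2, C3, C9 as in 23) | C=C1CCC[C@](C)(O)[C@H]2O[C@@H](C1)[C@H]3[C@@H]2[C@H]([C@@H](C)COS(=O)(=O)c4ccc(C)cc4)C[C@@H]5O[C@]35C | intermediate
20 | 11α,12α-epoxide of the briarellin tetracycle (2,9- and 3,16-ether bridges, C7=C19 methylene) | C=C1CCC[C@]2(C)OC[C@H](C)[C@@H]3C[C@@H]5O[C@]5(C)[C@@H]4[C@H]3[C@@H]2O[C@H]4C1 | intermediate
21 | 11α,12α-cyclic carbonate of the tetracycle | C=C1CCC[C@]2(C)OC[C@H](C)[C@@H]3C[C@@H]5OC(=O)O[C@]5(C)[C@@H]4[C@H]3[C@@H]2O[C@H]4C1 | intermediate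
22 | 11α,12α-diol of the tetracycle (deoctanoyl target) | C=C1CCC[C@]2(C)OC[C@H](C)[C@@H]3C[C@H](O)[C@](C)(O)[C@@H]4[C@H]3[C@@H]2O[C@H]4C1 | intermediate
23 | CNP0286133.1: 11α-hydroxy-12α-octanoyloxy tetracycle | C=C1CCC[C@]2(C)OC[C@H](C)[C@@H]3C[C@H](OC(=O)CCCCCCC)[C@](C)(O)[C@@H]4[C@H]3[C@@H]2O[C@H]4C1 | target

Total step count: 12. Longest linear sequence: 12 steps (1 → 23); 5 and 6 are used as purchased.

The three steps most likely to fail

Step 8 (ene closure of a ten-membered ring; neither the ring size nor the C9 configuration has precedent). The fallback sets out from ketone 14 and replaces the Lewis-acid ene reaction by a chromium-mediated allylation. Kinetic enolisation of the methyl ketone (KHMDS, PhNTf2, −78 °C) gives the enol triflate F1. Pd-catalysed Negishi coupling with Me3SiCH2ZnCl gives the allylsilane ester F2, and DIBAL-H at −78 °C gives the allylsilane aldehyde F3. NBS (propylene oxide, −78 °C) turns the allylsilane into the 2-substituted allylic bromide, the bromo aldehyde F4. CrCl2 in THF at high dilution (Nozaki–Hiyama allylation) then closes the ring and the route is rejoined at 17.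

Step 9 (two face selectivities in the epoxidation, then two ring closures in one pot; the 7-exo displacement by a tertiary alkoxide is the weakest link). The fallback sets out from 17 and runs the sequence stepwise with an electrophile-activated second closure. The bis-epoxide 18 is made with DMDO and, with one equivalent of NaH at 0 °C, stopped at the tetrahydrofuran alcohol 19, which is isolated. Finkelstein exchange (NaI, acetone) gives the iodide F5. Silver activation (AgOTf, 2,6-di-tert-butylpyridine, CH2Cl2) lets the neutral tertiary alcohol close the oxepane, and the route is rejoined at 20.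

Step 10 (chloride must open a hindered trisubstituted epoxide at C12 past the axial C10–C9 bond). The fallback sets out from 20 and gives up the double-inversion logic. Deoxygenation (WCl6/n-BuLi, THF) gives the 11,12-alkene F6. Ligand-free dihydroxylation (OsO4 cat., NMO, acetone/H2O, 0 °C) attacks the convex α face of the ring alkene; the exocyclic C7=C19 methylene may compete and the reaction must be stopped early. This gives the diol directly and the route is rejoined at 22.

Further compounds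
F1 | step 8 | methyl (1S,5R,6R)-2-methyl-6-[(1Z)-2-methyl-6-(trifluoromethanesulfonyloxy)hepta-1,6-dien-1-yl]-5-[(2R)-1-(tosyloxy)propan-2-yl]cyclohex-2-ene-1-carboxylate | Cc1ccc(cc1)S(=O)(=O)OC[C@H](C)[C@@H]2CC=C(C)[C@@H](C(=O)OC)[C@H]2/C=C(/C)CCCC(=C)OS(=O)(=O)C(F)(F)F
F2 | step 8 | methyl (1S,5R,6R)-2-methyl-6-[(1Z)-2-methyl-6-(trimethylsilylmethyl)hepta-1,6-dien-1-yl]-5-[(2R)-1-(tosyloxy)propan-2-yl]cyclohex-2-ene-1-carboxylate | Cc1ccc(cc1)S(=O)(=O)OC[C@H](C)[C@@H]2CC=C(C)[C@@H](C(=O)OC)[C@H]2/C=C(/C)CCCC(=C)C[Si](C)(C)C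
F3 | step 8 | (1S,5R,6R)-2-methyl-6-[(1Z)-2-methyl-6-(trimethylsilylmethyl)hepta-1,6-dien-1-yl]-5-[(2R)-1-(tosyloxy)propan-2-yl]cyclohex-2-ene-1-carbaldehyde | Cc1ccc(cc1)S(=O)(=O)OC[C@H](C)[C@@H]2CC=C(C)[C@@H](C=O)[C@H]2/C=C(/C)CCCC(=C)C[Si](C)(C)C
F4 | step 8 | (1S,5R,6R)-6-[(1Z)-6-(bromomethyl)-2-methylhepta-1,6-dien-1-yl]-2-methyl-5-[(2R)-1-(tosyloxy)propan-2-yl]cyclohex-2-ene-1-carbaldehyde | Cc1ccc(cc1)S(=O)(=O)OC[C@H](C)[C@@H]2CC=C(C)[C@@H](C=O)[C@H]2/C=C(/C)CCCC(=C)CBr
F5 | step 9 | 16-iodo analogue of 19 (11α,12α-epoxy-3-hydroxy-2,9-ether, C16–I) | C=C1CCC[C@](C)(O)[C@H]2O[C@@H](C1)[C@H]3[C@@H]2[C@H]([C@@H](C)CI)C[C@@H]5O[C@]35C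
F6 | step 10 | 11,12-alkene of the briarellin tetracycle (both ether bridges closed, C7=C19 methylene) | C=C1CCC[C@]2(C)OC[C@H](C)[C@@H]3CC=C(C)[C@@H]4[C@H]3[C@@H]2O[C@H]4C1
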